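**Assumptions (one line each)**
- Lupalbigenin (5,7,4'-trihydroxy-6,3'-diprenylisoflavone) has no stereocenters and no stereogenic alkenes, because each prenyl terminus is gem-dimethyl. "Single enantiomer" therefore does not apply.
- Genistein is commercial, so the chromone/isoflavone core is bought rather than built.
- The 7-OH of genistein (pKa about 7) is much more acidic than the 4'-OH and far more acidic than the chelated 5-OH. It can therefore be selectively mono-benzylated under stoichiometric mild base.

## Retrosynthetic overview
- Target ← 6,3'-diallylgenistein (7) by double olefin cross-metathesis of the two allyl groups with 2-methyl-2-butene (allyl → prenyl). This is the bold step.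
- Diallyl compound ← 5,4'-di-O-allyl-7-O-benzylgenistein (5) by a double aromatic Claisen rearrangement. The 5-O-allyl group can only migrate to C6, because C4a is blocked. The 4'-O-allyl group migrates to C3'. This avoids the C8-versus-C6 problem of direct prenylation.
- Compound 5 ← genistein by selective 7-O-benzylation, then O-allylation of the remaining 5-OH and 4'-OH.
- No ring is formed in the route. The isoflavone is already in genistein, and the steps are Bn protection, O-allylation, Claisen, debenzylation, then cross-metathesis.

## Route

**Step 1**
- Reactants: 1 (genistein), 2 (benzyl bromide)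
- Product: 3 (7-O-benzylgenistein)
- Conditions: BnBr (1.05 equiv), K2CO3 (1.0 equiv), DMF, rt, 12 h
- Reagents that add atoms: benzyl bromide, BrCc1ccccc1
- Why: Williamson etherification; the most acidic 7-phenoxide is alkylated preferentially, the chelated 5-OH is inert, and a small amount of 7,4'-bis-benzyl ether is removed by chromatography.

**Step 2**
- Reactants: 3, 4 (allyl bromide)
- Product: 5 (5,4'-di-O-allyl-7-O-benzylgenistein)
- Conditions: allyl bromide (4 equiv), K2CO3 (4 equiv), DMF, 70 °C, 8 h
- Reagents that add atoms: allyl bromide, C=CCBr
- Why: Williamson etherification; the reactive allylic bromide in excess and heat overcomes the H-bond-deactivated 5-OH, and the 4'-OH reacts readily.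

**Step 3**
- Reactants: 5
- Product: 6 (6,3'-diallyl-7-O-benzyl-5,4'-dihydroxyisoflavone)
- Conditions: PhNEt2, 210 °C (microwave, sealed tube), 1 h
- Reagents that add atoms: none
- Why: Double thermal aromatic Claisen ([3,3]) rearrangement. The 5-O-allyl group has only C6 as a free ortho position, and the 4'-O-allyl group goes to C3'. Regular allyl, not reverse-prenyl, is delivered, and the 7-OBn group blocks O7/C8 chemistry.

**Step 4**
- Reactants: 6
- Product: 7 (6,3'-diallylgenistein)
- Conditions: BCl3 (4 equiv), pentamethylbenzene (3 equiv), CH2Cl2, −78 → −40 °C, 1 h; MeOH quench
- Reagents that add atoms: none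
- Why: Lewis-acid cleavage of the aryl benzyl ether with a cation scavenger. It is done at the diallyl stage because terminal allyl alkenes tolerate BCl3 far better than prenyl alkenes, and hydrogenolysis is avoided so the alkenes survive.

**Step 5**
- Reactants: 7, 8 (2-methyl-2-butene)
- Product: 9 (lupalbigenin)
- Conditions: 2-methyl-2-butene (about 50 equiv), Hoveyda–Grubbs II (10 mol%), 1,4-benzoquinone (20 mol%), CH2Cl2, sealed tube, 45 °C, 24 h (catalyst added in two portions)
- Reagents that add atoms: 2-methyl-2-butene, CC=C(C)C
- Why: Ru-catalysed cross-metathesis of each terminal allyl alkene with the trisubstituted alkene. Loss of volatile propene and the large excess of 2-methyl-2-butene drive formation of the prenyl group, and the quinone suppresses Ru–H-mediated allyl → propenyl isomerisation. No stereocenter or E/Z issue arises.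

**Final checks**
- Atom balance: 7 is C21H18O5. Two allyl → prenyl conversions (+C2H4 each) give C25H26O5, which is lupalbigenin.
- Regiochemistry: the prenyls are at C6, between the 5-OH and 7-OH, and at C3', ortho to the 4'-OH. The 5,7,4'-OH pattern is restored in step 4, and the SMILES of 9 matches the target.
- Functional groups: the chromone C2=C3 and C4=O are untouched by every step. No step uses a reductant.

## Compound list
| No. | Name | SMILES | Role |
|---|---|---|---|
| 1 | Genistein | O=c1c(-c2ccc(O)cc2)coc2cc(O)cc(O)c12 | starting material |
| 2 | Benzyl bromide | BrCc1ccccc1 | starting material |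
| 3 | 7-O-Benzylgenistein | O=c1c(-c2ccc(O)cc2)coc2cc(OCc3ccccc3)cc(O)c12 | intermediate |
| 4 | Allyl bromide | C=CCBr | starting material |
| 5 | 5,4'-Di-O-allyl-7-O-benzylgenistein | O=c1c(-c2ccc(OCC=C)cc2)coc2cc(OCc3ccccc3)cc(OCC=C)c12 | intermediate |
| 6 | 6,3'-Diallyl-7-O-benzyl-5,4'-dihydroxyisoflavone | O=c1c(-c2ccc(O)c(CC=C)c2)coc2cc(OCc3ccccc3)c(CC=C)c(O)c12 | intermediate |
| 7 | 6,3'-Diallylgenistein | O=c1c(-c2ccc(O)c(CC=C)c2)coc2cc(O)c(CC=C)c(O)c12 | intermediate |
| 8 | 2-Methyl-2-butene | CC=C(C)C | starting material |
| 9 | Lupalbigenin | CC(C)=CCc1cc(-c2coc3cc(O)c(CC=C(C)C)c(O)c3c2=O)ccc1O | target (achiral) |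

## Totals
- Total steps: 5
- Longest linear sequence: 5 steps from genistein

## Three steps most likely to fail
1. **Step 5 (double cross-metathesis).** Risks are incomplete conversion of the second allyl group, allyl → propenyl isomerisation, and catalyst poisoning by three free phenols.
   - Fallback: change approach by protecting the phenols and ozonolysing the two allyl groups to aldehydes. Then do a double Wittig olefination with Ph3P=CMe2 (from isopropyltriphenylphosphonium iodide, base), followed by deprotection.
2. **Steps 2–3 (5-O-allylation and the double Claisen).** The chelated 5-OH may alkylate poorly, and the 5-O-allyl chromone may be sluggish or decompose at 210 °C.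
   - Fallback: build the A-ring with the C6 allyl already present. Make 2-hydroxy-4-benzyloxy-6-allyloxyacetophenone and do the Claisen at the ketone stage. Then make the 3-iodochromone (DMF-DMA, then I2) and carry out a Suzuki coupling with 3-allyl-4-hydroxyphenylboronic acid pinacol ester.
3. **Step 1 (7- versus 4'-selective benzylation).** Bis-benzylation and poor separation would cut the yield of 3.
   - Fallback: change approach by assembling the 7-O-benzyl-5-hydroxy core from 2,4-dihydroxy-6-benzyloxy-type precursors by the deoxybenzoin route (arylacetic acid, BF3·OEt2, then DMF/MeSO2Cl cyclisation).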